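**Retrosynthetic overview**
- The target is reached by acyl adjustment (C7 benzoate, C2/C3 acetates, C4/C5 unmasked) from a 1,6-epoxy-4,5-diol whose C2, C3 and C7 oxygens are benzyloxymethyl (BOM) ethers.
- That oxirane comes from a 4α,5α-epoxy-1α,6β-diol by a double Payne rearrangement (C6–O walks to C5, C1–O closes on C6); the epoxy diol comes from face-selective epoxidation of a cyclohexene.
- The cyclohexene is cut at C1–C6 and C2–C3 by a catalytic enantioselective Diels–Alder reaction into (1E,3E)-1-acetoxy-4-silyloxybutadiene and a 4-acyl-1,3-dioxol-2-one carrying an oxazolidinone.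
- Feature used: on the six-membered carbocycle, C1–O and C2–O are the only cis oxygen pair, while C7 (on C1), C3–O and a removable C6–O lie on the opposite face and C4/C5 can be an alkene. This is the pattern of an endo adduct of an (E,E)-1,4-dioxygenated diene with an acyl-dioxolone.
- Ring order: cyclohexene (step 6), then the 4,5-oxirane (step 9), which is transposed to the 1,6-oxirane (step 11).

Key step: step 6

**Remarks**
- Locants C1–C7 are those of the target: C1 is the quaternary ring carbon bearing C7, C2 and C3 the acetoxy carbons, C4 and C5 the carbinol carbons, C6 the oxirane CH. With the ring drawn flat and C1→C6 clockwise, β is toward the viewer and α away. The target is 1α,6α-epoxy, 1β-CH2OBz, 2α-OAc, 3β-OAc, 4α-OH, 5β-OH.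
- Assumption: the copper-bound dienophile reacts as the s-cis rotamer (ring C=C syn to the exocyclic C=O), as acrylimides do. On this basis the (S,S)-ligand opens the required Re face of C1. If the s-trans rotamer reacts, the (R,R)-ligand is used instead.
- The C2, C3 and C7 oxygens are carried as BOM ethers because they can be put on without forming an alkoxide and taken off by neutral hydrogenolysis.

**Route**

Step 1
Reactants: 1 (1E,3E)-buta-1,3-diene-1,4-diyl diacetate
Product: 3 (1E,3E)-4-(tert-butyldimethylsilyloxy)buta-1,3-dienyl acetate, via lithium dienolate 2 (not isolated)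
Conditions: MeLi (2.0 equiv), THF, −78 → −40 °C; then TBSCl (1.2 equiv), DMPU, −78 → 0 °C
Reagents that add atoms: TBSCl, CC(C)(C)[Si](C)(C)Cl
Why: Enol acetate cleavage by MeLi (acyl substitution, the acetyl group ending as lithium tert-butoxide) unmasks one dienolate without touching either C=C, so the E,E geometry is kept, and the silyl chloride traps the dienolate on oxygen (enolate O-silylation).

Step 2
Reactants: 4 glycerol carbonate (4-(hydroxymethyl)-1,3-dioxolan-2-one, racemic)
Product: 5 2-oxo-1,3-dioxolane-4-carboxylic acid (racemic)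
Conditions: TEMPO (cat.), PhI(OAc)2 (2.2 equiv), MeCN/H2O, rt
Reagents that add atoms: water, O
Why: Nitroxyl-catalysed oxidation with a hypervalent iodine oxidant takes the primary alcohol through the aldehyde hydrate to the acid under near-neutral conditions that leave the cyclic carbonate intact.

Step 3
Reactants: 5 2-oxo-1,3-dioxolane-4-carboxylic acid; 6 oxazolidin-2-one
Product: 8 3-(2-oxo-1,3-dioxolane-4-carbonyl)oxazolidin-2-one (racemic), via acid chloride 7 (not isolated)
Conditions: (COCl)2, DMF (cat.), CH2Cl2, 0 °C → rt, evaporate; then 6, Et3N, DMAP (cat.), CH2Cl2, 0 °C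
Reagents that add atoms: none
Why: Acid chloride formation followed by DMAP-catalysed N-acylation is standard imide synthesis; ring opening of the carbonate by β-elimination from C4 would be the reverse of a 5-endo-trig closure and should be slow.

Step 4
Reactants: 8 3-(2-oxo-1,3-dioxolane-4-carbonyl)oxazolidin-2-one
Product: 9 3-(4-bromo-2-oxo-1,3-dioxolane-4-carbonyl)oxazolidin-2-one (racemic)
Conditions: NBS (1.1 equiv), dibenzoyl peroxide (cat.), PhCF3, 85 °C
Reagents that add atoms: N-bromosuccinimide, O=C1CCC(=O)N1Br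
Why: Wohl–Ziegler radical bromination takes the weakest C–H bond, the tertiary captodative C4–H between the imide carbonyl and the carbonate oxygen, as in the α-bromination of lactide; a C5 bromide, if formed, would give the same alkene in step 5.

Step 5
Reactants: 9 3-(4-bromo-2-oxo-1,3-dioxolane-4-carbonyl)oxazolidin-2-one
Product: 10 3-(2-oxo-1,3-dioxole-4-carbonyl)oxazolidin-2-one
Conditions: Et3N (1.2 equiv), CH2Cl2, 0 °C
Reagents that add atoms: none
Why: Amine-induced E2 dehydrobromination, the reaction type that converts chloroethylene carbonate into vinylene carbonate, can only remove a C5 hydrogen because C4 carries none, and gives the enol carbonate conjugated with the imide.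

Step 6
Reactants: 3 (1E,3E)-4-(tert-butyldimethylsilyloxy)buta-1,3-dienyl acetate; 10 3-(2-oxo-1,3-dioxole-4-carbonyl)oxazolidin-2-one
Product: 11 (3aR,4S,7R,7aR)-7-(tert-butyldimethylsilyloxy)-2-oxo-7a-(2-oxooxazolidine-3-carbonyl)-3a,4,7,7a-tetrahydro-1,3-benzodioxol-4-yl acetate (cyclohex-4-ene with 1α,2α-carbonate, 1β-imide carbonyl C7, 3β-OAc, 6β-OTBS)
Conditions: [Cu((S,S)-t-Bu-box)](SbF6)2 (10 mol %, from CuCl2, ligand and AgSbF6), 3 (1.5–2 equiv), CH2Cl2, −78 → −20 °C; t-Bu-box = 2,2'-(propane-2,2-diyl)bis[(4S)-4-tert-butyl-4,5-dihydro-1,3-oxazole]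
Reagents that add atoms: none
Why: Proposed new method: two-point binding of the imide carbonyls of 10 to the cationic divalent copper centre lowers the LUMO of the dioxolone C=C and holds the acyl group in plane, so 3 should add in a concerted, asynchronous [4+2] cycloaddition, suprafacial on both partners, in which the C2–C3 bond leads and the C1–C6 bond follows and the cyclohexene is closed by intermolecular cycloaddition; the closest known reactions are the additions of 1-acetoxybutadiene and other 1-oxygenated dienes to 3-acryloyl- and 3-crotonoyl-oxazolidin-2-ones under the same catalyst, the α,β-dioxygenated trisubstituted alkene of 10 being the untested element. The cis C1–O/C2–O relationship is fixed by the dioxolone ring and the cis C3–OAc/C6–OTBS relationship by the E,E geometry of 3. Endo placement of the metal-bound acyl group, with the carbonate exo, puts C7 on the face of the C3 and C6 oxygens and the carbonate oxygens on the other face. Regiochemistry follows from the silyloxy group being the stronger donor: the largest HOMO coefficient sits on the acetoxy-bearing terminus, which bonds to the β-carbon C2, so the silyloxy carbon becomes C6 next to C1. The absolute configuration comes from the tert-butyl group of the (S,S)-ligand, which covers the Si face of C1 in the s-cis chelate and leaves the Re face open. The step thus needs acyl-endo over carbonate-endo selectivity, ortho regiochemistry and one open face, secured by chelation-enhanced secondary overlap, the OSi/OAc donor difference and the C2-symmetric ligand respectively.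

Step 7
Reactants: 11 Diels–Alder adduct
Product: 13 6β-(tert-butyldimethylsilyloxy)-1β-(hydroxymethyl)cyclohex-4-ene-1α,2α,3β-triol, via carbonate alcohol 12 (not isolated)
Conditions: LiBH4 (1.5 equiv), MeOH (1.5 equiv), THF, 0 °C; then K2CO3 (0.3 equiv), MeOH, 0 °C → rt
Reagents that add atoms: none
Why: Borohydride reduction of the N-acyl oxazolidinone (hydride adds to the exocyclic carbonyl, activated by the α-oxygen) is run while C1–O is still tied up in the carbonate, so no free α-alkoxide can attack the ring carbonyl; base-catalysed transesterification then removes carbonate and acetate without touching a stereocentre.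

Step 8
Reactants: 13 tetraol
Product: 14 2α,3β-bis(benzyloxymethoxy)-1β-(benzyloxymethoxymethyl)-6β-(tert-butyldimethylsilyloxy)cyclohex-4-en-1α-ol
Conditions: BOMCl (4 equiv), i-Pr2NEt (6 equiv), Bu4NI (cat.), CH2Cl2, 0 → 40 °C
Reagents that add atoms: benzyl chloromethyl ether, ClCOCc1ccccc1
Why: Etherification with the chloromethyl ether under amine base generates no alkoxide, so the C6 silyl group cannot migrate to C7–O, and the congested tertiary C1–OH is expected to stay free.

Step 9
Reactants: 14 tris-BOM cyclohexenol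
Product: 15 4α,5α-epoxy-2α,3β-bis(benzyloxymethoxy)-1β-(benzyloxymethoxymethyl)-6β-(tert-butyldimethylsilyloxy)cyclohexan-1α-ol
Conditions: mCPBA (2 equiv), CH2Cl2, 0 °C → rt
Reagents that add atoms: 3-chloroperbenzoic acid, OOC(=O)c1cccc(Cl)c1
Why: Prilezhaev epoxidation should occur on the α face, anti to both allylic substituents (C3–OBOM and C6–OTBS, both β) and syn to the hydrogen-bonding homoallylic C1–OH, which sets C4 and C5 by substrate control.

Step 10
Reactants: 15 silylated epoxy alcohol
Product: 16 4α,5α-epoxy-2α,3β-bis(benzyloxymethoxy)-1β-(benzyloxymethoxymethyl)cyclohexane-1α,6β-diol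
Conditions: TBAF (1.5 equiv), AcOH (1.5 equiv), THF, rt
Reagents that add atoms: none
Why: Fluoride-induced desilylation, buffered with acetic acid so that no free alkoxide starts the epoxide migration early, frees the C6 hydroxyl anti to the oxirane.

Step 11
Reactants: 16 epoxy diol
Product: 18 1α,6α-epoxy-2α,3β-bis(benzyloxymethoxy)-1β-(benzyloxymethoxymethyl)cyclohexane-4α,5β-diol, via 5β,6β-epoxide 17 (not isolated)
Conditions: t-BuOK (0.2 equiv), t-BuOH/THF, rt; aq NH4Cl
Reagents that add atoms: none
Why: Double Payne rearrangement: the β C6 alkoxide opens the α 4,5-oxirane at C5 by intramolecular backside attack (inversion at C5) and the α C1 alkoxide then opens the β 5,6-oxirane at C6 (inversion at C6), the reversible sequence ending at the only trisubstituted oxirane, which also trades a tertiary hydroxyl for a secondary one.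

Step 12
Reactants: 18 1,6-epoxy-4,5-diol
Product: 19 1α,6α-epoxy-2α,3β-bis(benzyloxymethoxy)-1β-(benzyloxymethoxymethyl)-4α,5β-bis(triethylsilyloxy)cyclohexane
Conditions: TESCl (2.5 equiv), imidazole (5 equiv), DMF, 0 °C → rt
Reagents that add atoms: chlorotriethylsilane, CC[Si](Cl)(CC)CC
Why: Silylation with a silyl chloride and imidazole is too weakly basic to reverse the epoxide migration and masks the two secondary hydroxyls.

Step 13
Reactants: 19 bis-silyl tris-BOM epoxide
Product: 20 1α,6α-epoxy-1β-(hydroxymethyl)-4α,5β-bis(triethylsilyloxy)cyclohexane-2α,3β-diol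
Conditions: H2 (1 atm), Pd(OH)2/C, EtOAc, rt
Reagents that add atoms: none
Why: Hydrogenolysis of the benzylic C–O bonds gives hemiacetals that lose formaldehyde; the oxirane, neither allylic nor benzylic, and the silyl ethers in an aprotic solvent should survive.

Step 14
Reactants: 20 triol
Product: 21 [1α,6α-epoxy-2α,3β-dihydroxy-4α,5β-bis(triethylsilyloxy)cyclohexan-1β-yl]methyl benzoate
Conditions: BzCl (1.05 equiv), pyridine, CH2Cl2, −40 → −10 °C
Reagents that add atoms: benzoyl chloride, O=C(Cl)c1ccccc1
Why: Esterification with one equivalent of acid chloride at low temperature selects the primary C7 hydroxyl over the two hindered secondary hydroxyls at C2 and C3.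

Step 15
Reactants: 21 benzoate diol
Product: 22 [2α,3β-diacetoxy-1α,6α-epoxy-4α,5β-bis(triethylsilyloxy)cyclohexan-1β-yl]methyl benzoate
Conditions: Ac2O (4 equiv), pyridine, DMAP (cat.), CH2Cl2, 0 °C → rt
Reagents that add atoms: acetic anhydride, CC(=O)OC(C)=O
Why: DMAP-catalysed acetylation esterifies both remaining secondary hydroxyls under conditions too mild to move acyl groups or open the oxirane.

Step 16
Reactants: 22 fully protected precursor
Product: 23 [(1S,2R,3S,4R,5R,6S)-2,3-diacetoxy-4,5-dihydroxy-7-oxabicyclo[4.1.0]heptan-1-yl]methyl benzoate (target)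
Conditions: HF·pyridine, pyridine, THF, 0 °C
Reagents that add atoms: none
Why: Buffered fluoride cleavage of the triethylsilyl ethers is near neutral, so neither acetate migration to the freed C4/C5 hydroxyls nor oxirane opening is expected.

**Compound list**
1 | (1E,3E)-buta-1,3-diene-1,4-diyl diacetate | CC(=O)O/C=C/C=C/OC(C)=O | starting material
2 | lithium (1E,3E)-4-acetoxybuta-1,3-dien-1-olate | CC(=O)O/C=C/C=C/[O-].[Li+] | intermediate
3 | (1E,3E)-4-(tert-butyldimethylsilyloxy)buta-1,3-dienyl acetate | CC(=O)O/C=C/C=C/O[Si](C)(C)C(C)(C)C | intermediate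
4 | glycerol carbonate, 4-(hydroxymethyl)-1,3-dioxolan-2-one (racemic) | OCC1COC(=O)O1 | starting material
5 | 2-oxo-1,3-dioxolane-4-carboxylic acid (racemic) | OC(=O)C1COC(=O)O1 | intermediate
6 | oxazolidin-2-one | O=C1NCCO1 | starting material
7 | 2-oxo-1,3-dioxolane-4-carbonyl chloride (racemic) | ClC(=O)C1COC(=O)O1 | intermediate
8 | 3-(2-oxo-1,3-dioxolane-4-carbonyl)oxazolidin-2-one (racemic) | O=C1OCC(O1)C(=O)N1CCOC1=O | intermediate
9 | 3-(4-bromo-2-oxo-1,3-dioxolane-4-carbonyl)oxazolidin-2-one (racemic) | O=C1OCC(Br)(O1)C(=O)N1CCOC1=O | intermediate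
10 | 3-(2-oxo-1,3-dioxole-4-carbonyl)oxazolidin-2-one | O=C1OC=C(O1)C(=O)N1CCOC1=O | intermediate
11 | (3aR,4S,7R,7aR)-7-(tert-butyldimethylsilyloxy)-2-oxo-7a-(2-oxooxazolidine-3-carbonyl)-3a,4,7,7a-tetrahydro-1,3-benzodioxol-4-yl acetate | CC(=O)O[C@H]1C=C[C@@H](O[Si](C)(C)C(C)(C)C)[C@]2(C(=O)N3CCOC3=O)OC(=O)O[C@H]12 | intermediate
12 | cyclohex-4-ene with 1α,2α-carbonate, 1β-CH2OH, 3β-OAc, 6β-OTBS | CC(=O)O[C@H]1C=C[C@@H](O[Si](C)(C)C(C)(C)C)[C@]2(CO)OC(=O)O[C@H]12 | intermediate
13 | 6β-(tert-butyldimethylsilyloxy)-1β-(hydroxymethyl)cyclohex-4-ene-1α,2α,3β-triol | O[C@H]1C=C[C@@H](O[Si](C)(C)C(C)(C)C)[C@@](O)(CO)[C@@H]1O | intermediate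
14 | 2α,3β-bis(benzyloxymethoxy)-1β-(benzyloxymethoxymethyl)-6β-(tert-butyldimethylsilyloxy)cyclohex-4-en-1α-ol | O(COCc3ccccc3)[C@H]1C=C[C@@H](O[Si](C)(C)C(C)(C)C)[C@@](O)(COCOCc2ccccc2)[C@@H]1OCOCc4ccccc4 | intermediate
15 | 4α,5α-epoxide of 14 | O(COCc3ccccc3)[C@H]1[C@@H]2O[C@@H]2[C@@H](O[Si](C)(C)C(C)(C)C)[C@@](O)(COCOCc5ccccc5)[C@@H]1OCOCc4ccccc4 | intermediate
16 | 4α,5α-epoxy-2α,3β-bis(benzyloxymethoxy)-1β-(benzyloxymethoxymethyl)cyclohexane-1α,6β-diol | O(COCc3ccccc3)[C@H]1[C@@H]2O[C@@H]2[C@@H](O)[C@@](O)(COCOCc5ccccc5)[C@@H]1OCOCc4ccccc4 | intermediate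
17 | 5β,6β-epoxy-2α,3β-bis(benzyloxymethoxy)-1β-(benzyloxymethoxymethyl)cyclohexane-1α,4α-diol | O(COCc3ccccc3)[C@H]1[C@H](O)[C@H]2O[C@H]2[C@@](O)(COCOCc5ccccc5)[C@@H]1OCOCc4ccccc4 | intermediate
18 | 1α,6α-epoxy-2α,3β-bis(benzyloxymethoxy)-1β-(benzyloxymethoxymethyl)cyclohexane-4α,5β-diol | O(COCc3ccccc3)[C@H]1[C@H](O)[C@@H](O)[C@@H]2O[C@]2(COCOCc5ccccc5)[C@@H]1OCOCc4ccccc4 | intermediate
19 | 4α,5β-bis(triethylsilyl) ether of 18 | O(COCc3ccccc3)[C@H]1[C@H](O[Si](CC)(CC)CC)[C@@H](O[Si](CC)(CC)CC)[C@@H]2O[C@]2(COCOCc5ccccc5)[C@@H]1OCOCc4ccccc4 | intermediate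
20 | 1α,6α-epoxy-1β-(hydroxymethyl)-4α,5β-bis(triethylsilyloxy)cyclohexane-2α,3β-diol | O[C@H]1[C@H](O[Si](CC)(CC)CC)[C@@H](O[Si](CC)(CC)CC)[C@@H]2O[C@]2(CO)[C@@H]1O | intermediate
21 | [1α,6α-epoxy-2α,3β-dihydroxy-4α,5β-bis(triethylsilyloxy)cyclohexan-1β-yl]methyl benzoate | O[C@H]1[C@H](O[Si](CC)(CC)CC)[C@@H](O[Si](CC)(CC)CC)[C@@H]2O[C@]2(COC(=O)c3ccccc3)[C@@H]1O | intermediate
22 | [2α,3β-diacetoxy-1α,6α-epoxy-4α,5β-bis(triethylsilyloxy)cyclohexan-1β-yl]methyl benzoate | CC(=O)O[C@H]1[C@H](O[Si](CC)(CC)CC)[C@@H](O[Si](CC)(CC)CC)[C@@H]2O[C@]2(COC(=O)c3ccccc3)[C@@H]1OC(C)=O | intermediate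
23 | [(1S,2R,3S,4R,5R,6S)-2,3-diacetoxy-4,5-dihydroxy-7-oxabicyclo[4.1.0]heptan-1-yl]methyl benzoate | CC(=O)O[C@H]1[C@H](O)[C@@H](O)[C@@H]2O[C@]2(COC(=O)c2ccccc2)[C@@H]1OC(C)=O | target

**Step count**
Total: 16 steps. Longest linear sequence: 15 steps (from 4 through steps 2–5 and 6–16); the diene branch adds step 1.

**Steps most likely to fail**

1. Step 6 (bears the label). The diene may add with the carbonate ring endo instead of the acyl group. The chelate may also twist out of plane, because C1 carries an oxygen where acrylimides carry hydrogen, and facial control would then be lost. A third risk is stepwise Mukaiyama–Michael addition of the silyl dienol ether with silyl transfer and no ring closure.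
 Fallback, known chemistry (dialkylaluminium chloride-promoted Diels–Alder reaction of N-enoyl oxazolidin-2-ones carrying a 4-substituent as covalent auxiliary): it sets out from 5 and 3 and comes back at 13. Acid 5 is coupled through acid chloride 7, as in step 3, with commercial (R)-4-benzyloxazolidin-2-one to (4R)-4-benzyl-3-(2-oxo-1,3-dioxolane-4-carbonyl)oxazolidin-2-one F1. This is brominated as in step 4 to (4R)-4-benzyl-3-(4-bromo-2-oxo-1,3-dioxolane-4-carbonyl)oxazolidin-2-one F2 and dehydrobrominated as in step 5 to (4R)-4-benzyl-3-(2-oxo-1,3-dioxole-4-carbonyl)oxazolidin-2-one F3. F3 and 3 with Me2AlCl (1.4 equiv, CH2Cl2, −78 °C) should give the benzyl-auxiliary cycloadduct F4 through the s-cis aluminium chelate, in which the benzyl group covers the Si face of C1. Unlike enantiomers, unwanted stereoisomers of F4 can be removed by chromatography or crystallisation. F4 is then taken through step 7 unchanged, which releases the auxiliary and gives 13 by way of 12.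

2. Step 11. The migration may stop part-way, with the oxirane distributed among 16, 17 and 18 under catalytic base in a protic medium.
 Fallback (sets out from 16, comes back at 19): 16 is converted into its disodium dialkoxide (NaH, THF, 0 °C). The equilibrium is then governed by alkoxide stability, which further disfavours the tertiary C1 alkoxide present in 16 and 17. TESCl is then added to the same flask. Silylation of the unhindered secondary C4 alkoxide, present only in 17 and 18, blocks the return to 16. The C5 alkoxide released by the second migration is silylated in turn, giving 19 directly. Any C6-silylated 16 is recycled with fluoride. No compound outside the list is made (F0).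

3. Step 7. Hydride may attack the ring carbonyl of the oxazolidinone, because the exocyclic carbonyl sits on a fully substituted carbon; this would open the heterocycle to a hydroxyethyl amide instead of releasing C7 as the alcohol.
 Fallback (sets out from 11, comes back at 13): treatment of 11 with LiOH/H2O2 (THF/H2O, 0 °C, then Na2SO3) uses hydroperoxide, which cleaves hindered imides at the exocyclic carbonyl. The same medium hydrolyses carbonate and acetate, giving 6β-(tert-butyldimethylsilyloxy)-1α,2α,3β-trihydroxycyclohex-4-ene-1β-carboxylic acid F5. Trimethylsilyldiazomethane (MeOH/toluene) gives methyl 6β-(tert-butyldimethylsilyloxy)-1α,2α,3β-trihydroxycyclohex-4-ene-1β-carboxylate F6. LiBH4 (THF, 0 °C) reduces this α-hydroxy ester to 13.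

**Further compounds**
F1 | step 6 | (4R)-4-benzyl-3-(2-oxo-1,3-dioxolane-4-carbonyl)oxazolidin-2-one (both dioxolane C4 epimers) | O=C1OCC(O1)C(=O)N1[C@H](Cc2ccccc2)COC1=O
F2 | step 6 | (4R)-4-benzyl-3-(4-bromo-2-oxo-1,3-dioxolane-4-carbonyl)oxazolidin-2-one | O=C1OCC(Br)(O1)C(=O)N1[C@H](Cc2ccccc2)COC1=O
F3 | step 6 | (4R)-4-benzyl-3-(2-oxo-1,3-dioxole-4-carbonyl)oxazolidin-2-one | O=C1OC=C(O1)C(=O)N1[C@H](Cc2ccccc2)COC1=O
F4 | step 6 | cycloadduct with 1α,2α-carbonate, 1β-[(4R)-4-benzyl-2-oxooxazolidine-3-carbonyl], 3β-OAc, 6β-OTBS | CC(=O)O[C@H]1C=C[C@@H](O[Si](C)(C)C(C)(C)C)[C@]2(C(=O)N3[C@H](Cc4ccccc4)COC3=O)OC(=O)O[C@H]12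
F0 | step 11 | none | none
F5 | step 7 | 6β-(tert-butyldimethylsilyloxy)-1α,2α,3β-trihydroxycyclohex-4-ene-1β-carboxylic acid | O[C@H]1C=C[C@@H](O[Si](C)(C)C(C)(C)C)[C@@](O)(C(O)=O)[C@@H]1O
F6 | step 7 | methyl 6β-(tert-butyldimethylsilyloxy)-1α,2α,3β-trihydroxycyclohex-4-ene-1β-carboxylate | O[C@H]1C=C[C@@H](O[Si](C)(C)C(C)(C)C)[C@@](O)(C(=O)OC)[C@@H]1O
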